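(Readings and results were computed with made-up constants.)

5 questions stood here, and I tried to answer them with one number.

| setting | Friday's | Wednesday's | Tuesday's | green | ochre | blue | amber |
|---|---|---|---|---|---|---|---|
| starting complex | 10 mM | 10 mM | 10 mM | 10 mM (fed, over 12 min) | 10 mM | 10 mM | 10 mM |
| incoming ligand | 0.95 equiv | 0.47 equiv | 0.71 equiv | 0.950 equiv | 0.950 equiv | 0.950 equiv (fed, over 12 min) | 0.950 equiv (in portions, 3, over 12 min) |
| remark | run made earlier | run made earlier | run made earlier | all else is in the flask from the start; the feed brings no volume worth counting | everything together at the start | all else is in the flask from the start; the feed brings no volume worth counting | first portion at the start, last at 12 min |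
| time |  |  |  | 20 min | 20 min | 20 min | 20 min |

| run | time / min | complex with three exchanged / % | complex with two exchanged / % |
|---|---|---|---|
| Friday's | 1.50 | 3.8 | 10.4 |
| Friday's | 2.50 | 7.5 | 12.2 |
| Friday's | 4.00 | 7.6 | 13.9 |
| Friday's | 8.00 | 10.2 | 13.5 |
| Friday's | 12.0 | 9.9 | 13.8 |
| Friday's | 20.0 | 9.6 | 12.8 |
| Wednesday's | 2.50 | 1.5 | 4.6 |
| Wednesday's | 5.00 | 1.2 | 5.5 |
| Wednesday's | 8.00 | 1.7 | 5.8 |
| Wednesday's | 10.0 | 1.3 | 5.5 |
| Wednesday's | 12.0 | 1.4 | 5.5 |
| Wednesday's | 15.0 | 1.2 | 6.6 |
| Tuesday's | 2.50 | 3.5 | 9.1 |
| Tuesday's | 5.00 | 4.9 | 9.7 |
| Tuesday's | 8.00 | 5.0 | 9.7 |
| Tuesday's | 10.0 | 4.5 | 10.1 |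
| Tuesday's | 12.0 | 4.7 | 9.0 |
| Tuesday's | 15.0 | 5.3 | 9.4 |

(readings scatter by 0.5 percentage points)

- which flask leads in amount of complex with three exchanged, in percent of the starting complex charged ("all alike" within 1.5 percentage points) (green / ochre / blue / amber / all alike)
- how much complex with three exchanged is there at the end, in percent of the starting complex charged: green
- how much complex with three exchanged is there at the end, in percent of the starting complex charged: ochre
- how much complex with three exchanged is there at the end, in percent of the starting complex charged: blue
- how much complex with three exchanged is there at the end, in percent of the starting complex charged: amber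

- the numbers in the tables scatter by 0.5 percentage points (one standard deviation)

I reckoned with the load, 0.950 for Friday's run: the equivalents of incoming ligand (the limiting reagent) per starting complex in the flask while the ligand lasts. If the steps go at similar pace, exchanges fall like chance hits with that mean, which leaves a starting share of exp(−load) and a tail of three or more:

tail = 1 − exp(−load) × (1 + load + load × load / 2) = 7.13%

Friday's last 3 readings of complex with three exchanged, over this tail, give a gain of 1.39. Gain times tail then gave 1.70% for Wednesday's run, read as 1.38%, and 4.91% for Tuesday's, read as 4.65%.

I took ochre, blue and amber to share Friday's load, and so about 9.91%. Green needed a clock as well, so one number was not enough. Friday's first reading of complex with two exchanged, held against the mean of its later readings, gave a rise time near 1.02 min, and I took that reading as the ligand time, the time scale of incoming ligand with the whole starting complex present. From it I estimated the share of complex entered in green while ligand lasts: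

entered = sqrt(2 × ligand time / feed time) = 41.2%

That raises green's load, and I reckoned 56.2% of the entered complex at three exchanged. Going round again, with half that share taken as no longer using ligand, gave 48.6% entered, a load of 1.95 and 21.0% for green.

The forecast named green: 20%, with 10%, 10% and 10% for ochre, blue and amber, holding that “product distribution depends only on ligand consumed, not its concentration”.

The flasks gave 19.6% in green, 9.64% in ochre, 9.65% in blue and 9.64% in amber.

    starting complex + incoming ligand → leaving ligand + complex with one exchanged (k = 1.60 M⁻¹ s⁻¹)
    complex with one exchanged + incoming ligand → leaving ligand + complex with two exchanged (k = 1.40 M⁻¹ s⁻¹)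
    complex with two exchanged + incoming ligand → leaving ligand + complex with three exchanged (k = 2.60 M⁻¹ s⁻¹)
    complex with three exchanged + incoming ligand ⇌ leaving ligand + complex with four exchanged (K = 0.610, k = 1.10 M⁻¹ s⁻¹)
    starting complex → decomposition product (k = 3.70 × 10⁻⁶ s⁻¹)

Ochre's starting complex stood at 37.6% against 38.7% from its load, beside 0% complex with four exchanged and 0.179% decomposition product. Amber's neighbour took 1.60 equiv of incoming ligand, a load of 1.60. That reckons to 20.2% starting complex and 30.1% complex with three exchanged. The neighbour ended with 17.7% starting complex and 29.8% complex with three exchanged.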